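**Assumption:** the target is delivered as the free hydrogen sulfate as drawn (it can be stored as its sodium salt). Descriptors used: ring (1S,6R), chain carbinyl carbon (2S), alkene 5E; the two ring methyls on the stereocentres are cis.

## Retrosynthetic overview

1. Sulfate ⇐ primary alcohol; the C(sp3)–C(sp2) bond next to the trisubstituted alkene ⇐ B-alkyl Suzuki coupling of a western (E)-vinyl iodide with the 9-BBN adduct of an eastern chiral 2-vinyl alkanol.
2. (E)-Vinyl iodide ⇐ Zr-catalysed carboalumination/iodination of a terminal alkyne on the (1S,6R)-1,2,6-trimethylcyclohex-2-enyl ring.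
3. Ring stereodiad (quaternary C–CH3 next to CH–CH3) ⇐ catalytic enantioselective protonation / 1,2-H / 1,2-methyl shift of an achiral 2,6,6-trimethylcyclohexene (key step); that alkene ⇐ enol triflate of 2,2,6-trimethylcyclohexanone + alkylzinc; ketone ⇐ 2-methylcyclohexanone.
4. Eastern stereocentre ⇐ Cu-catalysed asymmetric SN2′ alkylation of (E)-1,4-dibromobut-2-ene with a 3-(furan-3-yl)propyl Grignard reagent (from 3-bromofuran and 1,3-dibromopropane).
5. Rings: none is built; the cyclohexane and furan rings are bought, and the six-membered ring is only re-substituted by the 1,2-shift.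

## Route

**Step 1**
Reactants: 1 2-methylcyclohexan-1-one (racemic)
Product: 5 2,2,6-trimethylcyclohexan-1-one, via lithium 6-methylcyclohex-1-en-1-olate 2 (not isolated), via 2,6-dimethylcyclohexan-1-one 3 (not isolated), via lithium 2,6-dimethylcyclohex-1-en-1-olate 4 (not isolated)
Conditions: LDA, THF, −78 °C; MeI, −78 → 0 °C; then LDA, −78 → 0 °C; MeI, → rt (one pot)
Reagents that add atoms: iodomethane (MeI), CI
Why: Two successive kinetic lithium-enolate C-methylations (SN2 on MeI); whichever α-carbon is methylated first, the second methylation can only give the 2,2,6-pattern, and the racemic stereocentre is erased in step 2.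

**Step 2**
Reactants: 5 2,2,6-trimethylcyclohexan-1-one
Product: 7 2,6,6-trimethylcyclohex-1-en-1-yl trifluoromethanesulfonate, via lithium 2,6,6-trimethylcyclohex-1-en-1-olate 6 (not isolated)
Conditions: LDA, THF, −78 → 0 °C; PhNTf2, 0 °C → rt
Reagents that add atoms: N-phenylbis(trifluoromethanesulfonimide) (PhNTf2), O=S(=O)(N(c1ccccc1)S(=O)(=O)C(F)(F)F)C(F)(F)F
Why: Enolate O-triflation; one α-carbon is quaternary, so deprotonation can occur only at the CH(CH3) carbon and gives the tetrasubstituted enol triflate regiospecifically.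

**Step 3**
Reactants: 7 2,6,6-trimethylcyclohex-1-en-1-yl trifluoromethanesulfonate; 8 (4-bromobut-1-yn-1-yl)trimethylsilane
Product: 11 2-(but-3-yn-1-yl)-1,3,3-trimethylcyclohex-1-ene, via bromo[4-(trimethylsilyl)but-3-yn-1-yl]zinc 9 (not isolated), via trimethyl[4-(2,6,6-trimethylcyclohex-1-en-1-yl)but-1-yn-1-yl]silane 10 (not isolated)
Conditions: 8, Zn dust, LiCl, THF, 50 °C; then 7, PdCl2(dppf) (5 mol %), THF/NMP, 60 °C; then K2CO3, MeOH, rt
Reagents that add atoms: none
Why: Zinc insertion into the primary C–Br bond, then Pd-catalysed Negishi sp2–sp3 coupling at the enol triflate and base-mediated methanolysis of the C(sp)–Si bond; no stereocentre is involved.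

**Step 4**
Reactants: 11 2-(but-3-yn-1-yl)-1,3,3-trimethylcyclohex-1-ene
Product: 12 (5R,6S)-6-(but-3-yn-1-yl)-1,5,6-trimethylcyclohex-1-ene
Conditions: IDPi (confined BINOL-derived imidodiphosphorimidate Brønsted acid, N-triflyl core, bulky 3,3′-aryl wings; 5 mol %, whichever enantiomer delivers (5R,6S)-12), CHCl3, −40 °C
Reagents that add atoms: none
Why: Proposed new method: the confined chiral acid protonates the tetrasubstituted alkene enantioface-selectively at the chain-bearing carbon to give the cyclogeranyl-type tertiary cation held as a contact ion pair in the chiral anion; that axial H then shifts suprafacially to the methyl-bearing carbon, and the axial CH3 of the neighbouring CMe2 carbon migrates antiperiplanar to the chain-bearing carbon within the same chair (net anti addition of H and CH3 across the former C=C, which makes the two methyls cis and fixes both stereocentres); the counter-anion finally removes a ring CH2 proton next to the new cation to give the trisubstituted alkene; the closest known reactions are IDPi-catalysed asymmetric Wagner–Meerwein shifts of purely aliphatic alkenes and the BF3-promoted 1,2-H/1,2-CH3 (friedo) rearrangements of drimane-type olefins.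

**Step 5**
Reactants: 12 (5R,6S)-6-(but-3-yn-1-yl)-1,5,6-trimethylcyclohex-1-ene
Product: 14 (5R,6S)-6-[(3E)-4-iodo-3-methylbut-3-en-1-yl]-1,5,6-trimethylcyclohex-1-ene, via (E)-alkenyl(dimethyl)alane 13 (not isolated)
Conditions: Me3Al (2.5 equiv), Cp2ZrCl2 (0.25 equiv), CH2Cl2, 0 °C → rt; then I2, THF, −30 → 0 °C
Reagents that add atoms: trimethylaluminium, C[Al](C)C; iodine, II
Why: Negishi Zr-catalysed carboalumination adds CH3 and Al syn across the terminal alkyne (CH3 to the internal carbon) and iodinolysis of the C–Al bond goes with retention, so the (E)-iodide forms; the ring alkene and both stereocentres are untouched.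

**Step 6**
Reactants: 15 3-bromofuran; 16 1,3-dibromopropane
Product: 18 3-(3-bromopropyl)furan, via furan-3-yllithium 17 (not isolated)
Conditions: n-BuLi, THF, −78 °C; then 16 (4 equiv), DMPU, −78 → −45 °C
Reagents that add atoms: none
Why: Bromine–lithium exchange gives furan-3-yllithium (kept cold to prevent 3→2 isomerisation), which is mono-alkylated (SN2) by the excess dibromide.

**Step 7**
Reactants: 18 3-(3-bromopropyl)furan; 19 (E)-1,4-dibromobut-2-ene
Product: 21 3-[(4S)-4-(bromomethyl)hex-5-en-1-yl]furan, via [3-(furan-3-yl)propyl]magnesium bromide 20 (not isolated)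
Conditions: Mg, Et2O, rt; then 19, CuBr·SMe2 (3 mol %), (R,Rp)-Taniaphos (3.5 mol %), CH2Cl2, −78 °C (slow addition of 20)
Reagents that add atoms: none
Why: Cu-catalysed asymmetric allylic alkylation (SN2′) of a Grignard reagent: the chiral Cu(I)–diphosphine delivers the alkyl group to the γ-carbon of the allylic bromide and sets the branched stereocentre under ligand control (the ligand hand giving 4S is to be confirmed in a test run, the antipode being equally available), while the remaining homoallylic C–Br bond is inert at −78 °C.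

**Step 8**
Reactants: 21 3-[(4S)-4-(bromomethyl)hex-5-en-1-yl]furan
Product: 23 (2S)-2-ethenyl-5-(furan-3-yl)pentan-1-ol, via (2S)-2-ethenyl-5-(furan-3-yl)pentyl acetate 22 (not isolated)
Conditions: KOAc, 18-crown-6 (cat.), DMF, 70 °C; then K2CO3, MeOH, rt
Reagents that add atoms: potassium acetate, CC(=O)[O-].[K+]
Why: SN2 displacement of the primary bromide by acetate followed by transesterification with methanol; the reaction is at CH2, so the adjacent stereocentre keeps its configuration.

**Step 9**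
Reactants: 23 (2S)-2-ethenyl-5-(furan-3-yl)pentan-1-ol; 14 (5R,6S)-6-[(3E)-4-iodo-3-methylbut-3-en-1-yl]-1,5,6-trimethylcyclohex-1-ene
Product: 25 (2S,5E)-2-[3-(furan-3-yl)propyl]-6-methyl-8-[(1S,6R)-1,2,6-trimethylcyclohex-2-en-1-yl]oct-5-en-1-ol, via O,C-bis(9-BBN) adduct 24 (not isolated)
Conditions: 23, 9-BBN-H (2.3 equiv), THF, 0 °C → rt; then 14, PdCl2(dppf) (5 mol %), AsPh3, Cs2CO3, DMF/H2O, rt
Reagents that add atoms: none
Why: Anti-Markovnikov hydroboration of the vinyl group (the OH is masked in situ as its borinate) followed by B-alkyl Suzuki–Miyaura coupling, which retains the E geometry of the vinyl iodide; no stereocentre is touched.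

**Step 10**
Reactants: 25 (2S,5E)-2-[3-(furan-3-yl)propyl]-6-methyl-8-[(1S,6R)-1,2,6-trimethylcyclohex-2-en-1-yl]oct-5-en-1-ol
Product: 26 (2S,5E)-2-[3-(furan-3-yl)propyl]-6-methyl-8-[(1S,6R)-1,2,6-trimethylcyclohex-2-en-1-yl]oct-5-en-1-yl hydrogen sulfate
Conditions: SO3·pyridine (3 equiv), pyridine, 0 °C → rt, 1 h; then cold H+-form resin, MeOH
Reagents that add atoms: sulfur trioxide–pyridine complex, [O-]S(=O)(=O)[n+]1ccccc1
Why: O-sulfation of the primary alcohol with the SO3–pyridine complex is much faster than C-sulfonation of the furan at 0 °C; no stereocentre is touched.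

## Compound list

1 | 2-methylcyclohexan-1-one (racemic) | CC1CCCCC1=O | starting material
2 | lithium 6-methylcyclohex-1-en-1-olate | CC1CCCC=C1O[Li] | intermediate
3 | 2,6-dimethylcyclohexan-1-one (cis/trans mixture) | CC1CCCC(C)C1=O | intermediate
4 | lithium 2,6-dimethylcyclohex-1-en-1-olate | CC1CCCC(C)=C1O[Li] | intermediate
5 | 2,2,6-trimethylcyclohexan-1-one (racemic) | CC1CCCC(C)(C)C1=O | intermediate
6 | lithium 2,6,6-trimethylcyclohex-1-en-1-olate | CC1=C(O[Li])C(C)(C)CCC1 | intermediate
7 | 2,6,6-trimethylcyclohex-1-en-1-yl trifluoromethanesulfonate | CC1=C(OS(=O)(=O)C(F)(F)F)C(C)(C)CCC1 | intermediate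
8 | (4-bromobut-1-yn-1-yl)trimethylsilane (silyl = alkyne protecting group) | C[Si](C)(C)C#CCCBr | starting material
9 | bromo[4-(trimethylsilyl)but-3-yn-1-yl]zinc | C[Si](C)(C)C#CCC[Zn]Br | intermediate
10 | trimethyl[4-(2,6,6-trimethylcyclohex-1-en-1-yl)but-1-yn-1-yl]silane | CC1=C(CCC#C[Si](C)(C)C)C(C)(C)CCC1 | intermediate
11 | 2-(but-3-yn-1-yl)-1,3,3-trimethylcyclohex-1-ene | CC1=C(CCC#C)C(C)(C)CCC1 | intermediate
12 | (5R,6S)-6-(but-3-yn-1-yl)-1,5,6-trimethylcyclohex-1-ene | CC1=CCC[C@@H](C)[C@]1(C)CCC#C | intermediate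
13 | dimethyl{(1E)-2-methyl-4-[(1S,6R)-1,2,6-trimethylcyclohex-2-en-1-yl]but-1-en-1-yl}alumane | CC1=CCC[C@@H](C)[C@]1(C)CC/C(C)=C/[Al](C)C | intermediate
14 | (5R,6S)-6-[(3E)-4-iodo-3-methylbut-3-en-1-yl]-1,5,6-trimethylcyclohex-1-ene | CC1=CCC[C@@H](C)[C@]1(C)CC/C(C)=C/I | intermediate
15 | 3-bromofuran | Brc1ccoc1 | starting material
16 | 1,3-dibromopropane | BrCCCBr | starting material
17 | furan-3-yllithium | [Li]c1ccoc1 | intermediate
18 | 3-(3-bromopropyl)furan | BrCCCc1ccoc1 | intermediate
19 | (E)-1,4-dibromobut-2-ene | BrC/C=C/CBr | starting material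
20 | [3-(furan-3-yl)propyl]magnesium bromide | Br[Mg]CCCc1ccoc1 | intermediate
21 | 3-[(4S)-4-(bromomethyl)hex-5-en-1-yl]furan | C=C[C@H](CCCc1ccoc1)CBr | intermediate
22 | (2S)-2-ethenyl-5-(furan-3-yl)pentyl acetate | C=C[C@H](CCCc1ccoc1)COC(C)=O | intermediate
23 | (2S)-2-ethenyl-5-(furan-3-yl)pentan-1-ol | C=C[C@H](CCCc1ccoc1)CO | intermediate
24 | O,C-bis(9-borabicyclo[3.3.1]nonan-9-yl) adduct of 23 (B on the terminal carbon of the former vinyl group and on O; stereocentre spatially unchanged) | B1(C2CCCC1CCC2)CC[C@H](CCCc1ccoc1)COB1C2CCCC1CCC2 | intermediate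
25 | (2S,5E)-2-[3-(furan-3-yl)propyl]-6-methyl-8-[(1S,6R)-1,2,6-trimethylcyclohex-2-en-1-yl]oct-5-en-1-ol | CC1=CCC[C@@H](C)[C@]1(C)CC/C(C)=C/CC[C@H](CCCc1ccoc1)CO | intermediate
26 | (2S,5E)-2-[3-(furan-3-yl)propyl]-6-methyl-8-[(1S,6R)-1,2,6-trimethylcyclohex-2-en-1-yl]oct-5-en-1-yl hydrogen sulfate | CC1=CCC[C@@H](C)[C@]1(C)CC/C(C)=C/CC[C@H](CCCc1ccoc1)COS(=O)(=O)O | target

## Summary

Total steps: 10. Longest linear sequence: 7 (steps 1–5, 9, 10).

**Steps most likely to fail**

Step 4 (proposed new step). The risks are plain alkene isomerisation without methyl migration, syn instead of anti H/CH3 delivery (the trans-dimethyl diastereomer), further cationic shifts, or low ee. The fallback uses known chemistry, sets out from 1 and comes back at 12. α-Chlorination of 1 (SO2Cl2, CCl4) gives 2-chloro-2-methylcyclohexan-1-one F1, and dehydrochlorination (LiCl, DMF, 100 °C) gives 2-methylcyclohex-2-en-1-one F2. Cu-catalysed asymmetric conjugate addition of Me3Al (CuTC, chiral phosphoramidite, Et2O, −30 °C) gives dimethylaluminium (3R)-2,3-dimethylcyclohex-1-en-1-olate F3. Activation with MeLi and allylation with allyl iodide (HMPA) anti to the new methyl gives (2S,3R)-2,3-dimethyl-2-(prop-2-en-1-yl)cyclohexan-1-one F4. KHMDS gives potassium (5R,6S)-5,6-dimethyl-6-(prop-2-en-1-yl)cyclohex-1-en-1-olate F5, which PhNTf2 converts into (5R,6S)-5,6-dimethyl-6-(prop-2-en-1-yl)cyclohex-1-en-1-yl trifluoromethanesulfonate F6. Fe(acac)3-catalysed coupling with MeMgBr gives (5R,6S)-1,5,6-trimethyl-6-(prop-2-en-1-yl)cyclohex-1-ene F7. Aldehyde-selective (nitrite-modified) Wacker oxidation of the terminal alkene gives 3-[(1S,6R)-1,2,6-trimethylcyclohex-2-en-1-yl]propanal F8, and Ohira–Bestmann homologation (dimethyl (1-diazo-2-oxopropyl)phosphonate, K2CO3, MeOH) gives 12.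

Step 3. The sp2–sp3 coupling at a tetrasubstituted, doubly flanked enol triflate may stall or give reduction products. The fallback sets out from 5 and comes back at 11. Condensation of 5 with 2,4,6-triisopropylbenzenesulfonohydrazide gives N′-(2,2,6-trimethylcyclohexylidene)-2,4,6-tri(propan-2-yl)benzenesulfonohydrazide F9. A Shapiro reaction (n-BuLi, THF/TMEDA, −78 → 0 °C) gives (2,6,6-trimethylcyclohex-1-en-1-yl)lithium F10. Opening of oxirane (BF3·OEt2, −78 °C) gives 2-(2,6,6-trimethylcyclohex-1-en-1-yl)ethan-1-ol F11. I2/PPh3/imidazole gives 2-(2-iodoethyl)-1,3,3-trimethylcyclohex-1-ene F12, and SN2 displacement with lithium acetylide–ethylenediamine in DMSO gives 11.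

Step 7. The SN2′/SN2 ratio and the ee with this functionalised Grignard reagent and the dibromide are not assured. The fallback is auxiliary-controlled, sets out from 18 and comes back at 23. Finkelstein exchange (NaI, acetone) gives 3-(3-iodopropyl)furan F13. The sodium dienolate of (S)-4-benzyl-3-[(E)-but-2-enoyl]-1,3-oxazolidin-2-one (NaHMDS, THF, −78 °C) is alkylated at the α-carbon, anti to the benzyl group, to give (4S)-4-benzyl-3-[(2S)-2-ethenyl-5-(furan-3-yl)pentanoyl]-1,3-oxazolidin-2-one F14. LiBH4 (Et2O, 0 °C) then gives 23.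

## Further compounds

F1 | step 4 | 2-chloro-2-methylcyclohexan-1-one | CC1(Cl)CCCCC1=O
F2 | step 4 | 2-methylcyclohex-2-en-1-one | CC1=CCCCC1=O
F3 | step 4 | dimethylaluminium (3R)-2,3-dimethylcyclohex-1-en-1-olate | C[Al](C)OC1=C(C)[C@H](C)CCC1
F4 | step 4 | (2S,3R)-2,3-dimethyl-2-(prop-2-en-1-yl)cyclohexan-1-one | O=C1CCC[C@@H](C)[C@]1(C)CC=C
F5 | step 4 | potassium (5R,6S)-5,6-dimethyl-6-(prop-2-en-1-yl)cyclohex-1-en-1-olate | [K]OC1=CCC[C@@H](C)[C@]1(C)CC=C
F6 | step 4 | (5R,6S)-5,6-dimethyl-6-(prop-2-en-1-yl)cyclohex-1-en-1-yl trifluoromethanesulfonate | O=S(=O)(OC1=CCC[C@@H](C)[C@]1(C)CC=C)C(F)(F)F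
F7 | step 4 | (5R,6S)-1,5,6-trimethyl-6-(prop-2-en-1-yl)cyclohex-1-ene | CC1=CCC[C@@H](C)[C@]1(C)CC=C
F8 | step 4 | 3-[(1S,6R)-1,2,6-trimethylcyclohex-2-en-1-yl]propanal | CC1=CCC[C@@H](C)[C@]1(C)CCC=O
F9 | step 3 | N′-(2,2,6-trimethylcyclohexylidene)-2,4,6-tri(propan-2-yl)benzenesulfonohydrazide | CC1CCCC(C)(C)C1=NNS(=O)(=O)c1c(C(C)C)cc(C(C)C)cc1C(C)C
F10 | step 3 | (2,6,6-trimethylcyclohex-1-en-1-yl)lithium | CC1=C([Li])C(C)(C)CCC1
F11 | step 3 | 2-(2,6,6-trimethylcyclohex-1-en-1-yl)ethan-1-ol | CC1=C(CCO)C(C)(C)CCC1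
F12 | step 3 | 2-(2-iodoethyl)-1,3,3-trimethylcyclohex-1-ene | CC1=C(CCI)C(C)(C)CCC1
F13 | step 7 | 3-(3-iodopropyl)furan | ICCCc1ccoc1
F14 | step 7 | (4S)-4-benzyl-3-[(2S)-2-ethenyl-5-(furan-3-yl)pentanoyl]-1,3-oxazolidin-2-one | C=C[C@H](CCCc1ccoc1)C(=O)N1[C@@H](Cc2ccccc2)COC1=O
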